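**Retrosynthetic overview**
1. Target 12 ⇒ ether 11 by a late C7'–OOH bond formation: singlet-oxygen (Schenck) ene reaction on the Δ6' olefin, which also creates the (E)-Δ5' olefin.
2. Ether 11 ⇒ 4-hydroxy-5-methylcoumarin 3 + diol 10 by the C1'–O ether bond (Mitsunobu, selective for the primary allylic hydroxyl).
3. Diol 10 ⇒ enal 7 + tertiary allyl boronate 6: a new chiral-acid-catalysed linear prenylboration makes C4'–C5' and sets the only stereocentre (4'R).
4. Rings: the benzene ring is bought; only the pyranone ring of the coumarin is built (step 1).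

Assumption: compounds 1, 4 and 7, diethyl carbonate, pinacolborane and (R)-TRIP are purchased; side-chain atoms are numbered C1'–C8' from the ether CH2.

**Route**

Step 1
Reactants: 1 2'-hydroxy-6'-methylacetophenone
Product: 3 4-hydroxy-5-methylcoumarin, via β-keto ester 2 (not isolated)
Conditions: NaH (3 equiv), (EtO)2CO, toluene, 110 °C; then aq. HCl
Reagents that add atoms: diethyl carbonate, CCOC(=O)OCC
Why: Claisen-type C-acylation of the methyl ketone enolate by diethyl carbonate, then lactonisation of the β-keto ester onto the phenoxide (standard 4-hydroxycoumarin synthesis); no stereocentre.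

Step 2
Reactants: 4 prenyl bromide (1-bromo-3-methylbut-2-ene)
Product: 6 4,4,5,5-tetramethyl-2-(2-methylbut-3-en-2-yl)-1,3,2-dioxaborolane, via prenylmagnesium bromide 5 (not isolated)
Conditions: Mg, HBpin, THF, 25 °C (Barbier)
Reagents that add atoms: pinacolborane, CC1(C)OBOC1(C)C
Why: Barbier borylation in which the prenyl Grignard formed in situ attacks boron through its γ-carbon (SE2') with loss of hydride, giving the kinetic tertiary allyl boronate, which as a pinacol ester does not undergo 1,3-boron shift; no stereocentre.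

Step 3
Reactants: 6 4,4,5,5-tetramethyl-2-(2-methylbut-3-en-2-yl)-1,3,2-dioxaborolane, 7 (E)-4-acetoxy-2-methylbut-2-enal
Product: 10 (2E,4R)-3,7-dimethylocta-2,6-diene-1,4-diol, via borate ester 8 (not isolated), via hydroxy acetate 9 (not isolated)
Conditions: (R)-TRIP (5 mol %), 4 Å MS, toluene, −30 → 0 °C; then K2CO3, MeOH, rt
Reagents that add atoms: none
Why: Proposed new method: chiral-phosphoric-acid-catalysed allylboration of an enal with an achiral tertiary (α,α-dimethylallyl) pinacol boronate, in which the acid hydrogen-bonds the pseudo-axial boronate oxygen and the formyl C–H of a closed six-membered chair transition state, so that the unsubstituted CH2 terminus adds to the aldehyde Re face (4R, expected with (R)-TRIP) while the boron-bearing CMe2 carbon becomes the alkene terminus, giving the linear prenyl carbinol with no E/Z issue and little racemic background because the hindered boronate is slow without acid; the closest known reactions are the TRIP-catalysed allyl- and crotylboration of aldehydes with primary allyl boronates and the uncatalysed γ-selective addition of α,α-disubstituted allyl boronates, and the methanolysis in the same pot cleaves the O–B bond and the acetate.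

Step 4
Reactants: 3 4-hydroxy-5-methylcoumarin, 10 (2E,4R)-3,7-dimethylocta-2,6-diene-1,4-diol
Product: 11 4-{[(2E,4R)-4-hydroxy-3,7-dimethylocta-2,6-dien-1-yl]oxy}-5-methyl-2H-chromen-2-one
Conditions: PPh3, DIAD, THF, 0 °C → rt
Reagents that add atoms: none
Why: Mitsunobu etherification in which the acidic vinylogous-acid O–H of 3 is O-alkylated by SN2 at the activated, less hindered primary allylic hydroxyl (C1') of 10; the secondary C4' carbinol is not a reacting centre and stays R, and the E-olefin, which rules out cyclisation to a dihydrofuran, is kept.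

Step 5
Reactants: 11 4-{[(2E,4R)-4-hydroxy-3,7-dimethylocta-2,6-dien-1-yl]oxy}-5-methyl-2H-chromen-2-one
Product: 12 4-{[(2E,4R,5E)-7-hydroperoxy-4-hydroxy-3,7-dimethylocta-2,5-dien-1-yl]oxy}-5-methyl-2H-chromen-2-one
Conditions: O2, TPP (1 mol %), visible light (>400 nm), CH2Cl2, 0 °C
Reagents that add atoms: dioxygen (as singlet oxygen), O=O
Why: Schenck ene reaction of singlet oxygen at the most electron-rich, trialkyl-substituted Δ6' olefin (the Δ2' olefin is deactivated by two allylic oxygens and the push–pull coumarin C3=C4 bond is inert), where abstraction of an allylic C5'–H gives the tertiary C7' hydroperoxide with the transposed (E)-Δ5' olefin and leaves C4' untouched.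

**Compound list**
1 | 1-(2-hydroxy-6-methylphenyl)ethan-1-one (2'-hydroxy-6'-methylacetophenone) | CC(=O)c1c(C)cccc1O | starting material
2 | ethyl 3-(2-hydroxy-6-methylphenyl)-3-oxopropanoate (β-keto ester, sodium salt in the flask) | CCOC(=O)CC(=O)c1c(C)cccc1O | intermediate (not isolated)
3 | 4-hydroxy-5-methyl-2H-chromen-2-one (4-hydroxy-5-methylcoumarin) | Cc1cccc2oc(=O)cc(O)c12 | intermediate
4 | 1-bromo-3-methylbut-2-ene (prenyl bromide) | CC(C)=CCBr | starting material
5 | (3-methylbut-2-en-1-yl)magnesium bromide | CC(C)=CC[Mg]Br | intermediate (not isolated)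
6 | 4,4,5,5-tetramethyl-2-(2-methylbut-3-en-2-yl)-1,3,2-dioxaborolane | C=CC(C)(C)B1OC(C)(C)C(C)(C)O1 | intermediate
7 | (2E)-3-methyl-4-oxobut-2-en-1-yl acetate [(E)-4-acetoxy-2-methylbut-2-enal] | C/C(=C\COC(C)=O)C=O | starting material
8 | (2E,4R)-3,7-dimethyl-4-[(4,4,5,5-tetramethyl-1,3,2-dioxaborolan-2-yl)oxy]octa-2,6-dien-1-yl acetate | C/C(=C\COC(C)=O)[C@H](OB1OC(C)(C)C(C)(C)O1)CC=C(C)C | intermediate (not isolated)
9 | (2E,4R)-4-hydroxy-3,7-dimethylocta-2,6-dien-1-yl acetate | C/C(=C\COC(C)=O)[C@H](O)CC=C(C)C | intermediate (not isolated)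
10 | (2E,4R)-3,7-dimethylocta-2,6-diene-1,4-diol | C/C(=C\CO)[C@H](O)CC=C(C)C | intermediate
11 | 4-{[(2E,4R)-4-hydroxy-3,7-dimethylocta-2,6-dien-1-yl]oxy}-5-methyl-2H-chromen-2-one | C/C(=C\COc1cc(=O)oc2cccc(C)c12)[C@H](O)CC=C(C)C | intermediate
12 | 4-{[(2E,4R,5E)-7-hydroperoxy-4-hydroxy-3,7-dimethylocta-2,5-dien-1-yl]oxy}-5-methyl-2H-chromen-2-one | C/C(=C\COc1cc(=O)oc2cccc(C)c12)[C@H](O)/C=C/C(C)(C)OO | target

**Step count and risks**
Total steps: 5. Longest linear sequence: 4 (4 → 6 → 10 → 11 → 12).

Most likely to fail: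

Step 3 (the proposed new step). The hindered tertiary boronate may react too slowly, give poor facial control, or give the opposite sense (then (S)-TRIP is used). The fallback uses known chemistry, sets out from 7 and comes back at 10. The established (R)-TRIP-catalysed allylboration with commercial allylboronic acid pinacol ester (toluene, −30 °C) gives (2E,4R)-3-methyl-4-[(4,4,5,5-tetramethyl-1,3,2-dioxaborolan-2-yl)oxy]hepta-2,6-dien-1-yl acetate F1. This is methanolysed in the same pot (K2CO3, MeOH) through (2E,4R)-4-hydroxy-3-methylhepta-2,6-dien-1-yl acetate F2 to (2E,4R)-3-methylhepta-2,6-diene-1,4-diol F3. Cross-metathesis of F3 with excess 2-methyl-2-butene (Grubbs II, CH2Cl2, 40 °C) converts the terminal vinyl group into the isopropylidene and gives 10; the trisubstituted Δ2 olefin does not take part.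

Step 5. The ene reaction also abstracts hydrogen from the (Z)-methyl group, so the secondary C6' hydroperoxide (Δ7') is expected in roughly equal amount and must be separated; over-oxidation of the Δ2' olefin is a minor risk. The fallback sets out from 11 and comes back at 12. Epoxidation of the electron-rich Δ6' olefin (mCPBA, NaHCO3, CH2Cl2, −20 °C) gives 4-{[(2E,4R)-5-(3,3-dimethyloxiran-2-yl)-4-hydroxy-3-methylpent-2-en-1-yl]oxy}-5-methyl-2H-chromen-2-one F5 (C6' epimers). Ring-opening at the secondary carbon with PhSeNa ((PhSe)2, NaBH4, EtOH) gives 4-{[(2E,4R)-4,7-dihydroxy-3,7-dimethyl-6-(phenylselanyl)oct-2-en-1-yl]oxy}-5-methyl-2H-chromen-2-one F6. Oxidation (H2O2, THF, 0 °C) gives the corresponding selenoxide 4-{[(2E,4R)-6-(benzeneseleninyl)-4,7-dihydroxy-3,7-dimethyloct-2-en-1-yl]oxy}-5-methyl-2H-chromen-2-one F7, whose syn-elimination away from the carbinol (Sharpless–Lauer sequence) gives regiospecifically 4-{[(2E,4R,5E)-4,7-dihydroxy-3,7-dimethylocta-2,5-dien-1-yl]oxy}-5-methyl-2H-chromen-2-one F8. Acid-catalysed exchange of the tertiary allylic hydroxyl (50% H2O2, cat. H2SO4, Et2O, 0 °C) then gives 12. The weak point of this fallback is competing ionisation at the doubly allylic C4' carbinol.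

Step 4. The coumarin is ambident (2-alkoxychromone and C3-alkylated by-products, made worse by the peri 5-methyl group), and the secondary hydroxyl of 10 may compete. The fallback sets out from 10 and comes back at 11. Primary-selective Corey–Kim chlorination (NCS, Me2S, CH2Cl2, −20 °C) gives (2E,4R)-1-chloro-3,7-dimethylocta-2,6-dien-4-ol F4. Classical SN2 O-alkylation of 3 with F4 (K2CO3, DMF, rt) then gives 11.

**Further compounds**
F1 | step 3 | (2E,4R)-3-methyl-4-[(4,4,5,5-tetramethyl-1,3,2-dioxaborolan-2-yl)oxy]hepta-2,6-dien-1-yl acetate | C/C(=C\COC(C)=O)[C@H](OB1OC(C)(C)C(C)(C)O1)CC=C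
F2 | step 3 | (2E,4R)-4-hydroxy-3-methylhepta-2,6-dien-1-yl acetate | C/C(=C\COC(C)=O)[C@H](O)CC=C
F3 | step 3 | (2E,4R)-3-methylhepta-2,6-diene-1,4-diol | C/C(=C\CO)[C@H](O)CC=C
F4 | step 4 | (2E,4R)-1-chloro-3,7-dimethylocta-2,6-dien-4-ol | C/C(=C\CCl)[C@H](O)CC=C(C)C
F5 | step 5 | 4-{[(2E,4R)-5-(3,3-dimethyloxiran-2-yl)-4-hydroxy-3-methylpent-2-en-1-yl]oxy}-5-methyl-2H-chromen-2-one | C/C(=C\COc1cc(=O)oc2cccc(C)c12)[C@H](O)CC1OC1(C)C
F6 | step 5 | 4-{[(2E,4R)-4,7-dihydroxy-3,7-dimethyl-6-(phenylselanyl)oct-2-en-1-yl]oxy}-5-methyl-2H-chromen-2-one | C/C(=C\COc1cc(=O)oc2cccc(C)c12)[C@H](O)CC([Se]c1ccccc1)C(C)(C)O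
F7 | step 5 | 4-{[(2E,4R)-6-(benzeneseleninyl)-4,7-dihydroxy-3,7-dimethyloct-2-en-1-yl]oxy}-5-methyl-2H-chromen-2-one | C/C(=C\COc1cc(=O)oc2cccc(C)c12)[C@H](O)CC([Se](=O)c1ccccc1)C(C)(C)O
F8 | step 5 | 4-{[(2E,4R,5E)-4,7-dihydroxy-3,7-dimethylocta-2,5-dien-1-yl]oxy}-5-methyl-2H-chromen-2-one | C/C(=C\COc1cc(=O)oc2cccc(C)c12)[C@H](O)/C=C/C(C)(C)O
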